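**Retrosynthetic overview** (ring A: C1 OMe, C2 OH, C3 OAr, C4–C6 Br; ring B: the 2,4-dibromophenyl group)
- The target comes from its O-benzyl ether. All three ring A bromines trace back to one amino group at C5: C5–Br by Sandmeyer reaction, C4–Br and C6–Br by bromination ortho to the amine. The aniline comes from a 4-nitrophenol.
- Ring A of 2-aryloxy-6-methoxy-4-nitrophenol is cut at C3–C4 and C1–C6. The first bond is an intermolecular aldol between 1-(2,4-dibromophenoxy)-3-methoxypropan-2-one and sodium nitromalonaldehyde, followed by a ring-closing aldol condensation and aromatisation.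
- The ketone comes from 2,4-dibromophenol and methyl glycidyl ether (epoxide opening, then oxidation), so the future diaryl ether C–O bond is made as a simple alkyl aryl ether. The nitromalonaldehyde salt comes from mucobromic acid and NaNO2.
- Ring order: ring B is bought. Ring A is the only ring built, in step 4.

Assumption: the target has no stereocentre and its diaryl ether axis rotates freely, so it is achiral and needs no stereocontrol. The transient stereocentres in 3 and 7 are erased later.

**Step 1**
Reactants: 1 2,4-dibromophenol; 2 methyl glycidyl ether (2-(methoxymethyl)oxirane, racemic)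
Product: 3 1-(2,4-dibromophenoxy)-3-methoxypropan-2-ol (racemic)
Conditions: 2 (1.3 equiv), K2CO3 (0.2 equiv), DMF, 90 °C, 16 h
Reagents that add atoms: none
Why: Base-catalysed SN2 epoxide opening by the phenoxide of 1 occurs at the unhindered terminal CH2, and the carbinol stereocentre (racemic because 2 is racemic) is erased in step 2.

**Step 2**
Reactants: 3 1-(2,4-dibromophenoxy)-3-methoxypropan-2-ol
Product: 4 1-(2,4-dibromophenoxy)-3-methoxypropan-2-one
Conditions: Dess–Martin periodinane (1.3 equiv), CH2Cl2, 0 °C → rt, 2 h
Reagents that add atoms: none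
Why: Dess–Martin oxidation converts the secondary alcohol to the ketone under neutral, non-enolising conditions that leave the aryl bromides and both ethers untouched and create no stereocentre.

**Step 3**
Reactants: 5 mucobromic acid ((Z)-2,3-dibromo-4-oxobut-2-enoic acid, mainly present as its cyclic lactol)
Product: 6 sodium nitromalonaldehyde monohydrate, Na[OCH=C(NO2)CHO]·H2O
Conditions: NaNO2 (3.7 equiv), H2O/EtOH, 54 °C, then 0 °C, recrystallise from aq. EtOH (impact-sensitive salt: use a shield, do not dry with heat, use promptly)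
Reagents that add atoms: sodium nitrite NaNO2, [Na+].[O-]N=O; water, O
Why: Nucleophilic vinylic substitution (addition–elimination) of the two C–Br bonds by nitrite and water, followed by decarboxylation, gives the strongly stabilised nitromalonaldehyde anion, which crystallises on cooling in a long-established preparative procedure without forming a stereocentre.

**Step 4** (key step)
Reactants: 4 1-(2,4-dibromophenoxy)-3-methoxypropan-2-one; 6 sodium nitromalonaldehyde monohydrate
Product: 8 2-(2,4-dibromophenoxy)-6-methoxy-4-nitrophenol, via open-chain aldol adduct 7 (not isolated)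
Conditions: 6 (1.1 equiv), NaOH (1.1 equiv, 1 M aq.), EtOH/H2O, 0 °C → rt, 24–48 h; then 2 M HCl to pH 2
Reagents that add atoms: none
Why: In this nitromalonaldehyde–ketone phenol synthesis the enolate of 4 adds to one formyl group of 6 (intermolecular aldol, giving 7 as an irrelevant diastereomer mixture), the second α-carbon closes ring A by intramolecular aldol condensation, and loss of two waters with aromatisation erases all stereocentres and gives a single regioisomer whichever α-carbon reacts first.

**Step 5**
Reactants: 8 2-(2,4-dibromophenoxy)-6-methoxy-4-nitrophenol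
Product: 9 2-(benzyloxy)-1-(2,4-dibromophenoxy)-3-methoxy-5-nitrobenzene
Conditions: BnBr (1.3 equiv), K2CO3 (2 equiv), DMF, 60 °C, 6 h
Reagents that add atoms: benzyl bromide, BrCc1ccccc1
Why: Williamson ether synthesis (SN2) on the acidic nitrophenol masks the hydroxyl, so the later 4-aminophenol stage cannot be oxidised to a quinone imine by NBS or nitrite.

**Step 6**
Reactants: 9 2-(benzyloxy)-1-(2,4-dibromophenoxy)-3-methoxy-5-nitrobenzene
Product: 10 4-(benzyloxy)-3-(2,4-dibromophenoxy)-5-methoxyaniline
Conditions: Fe powder (6 equiv), NH4Cl (6 equiv), EtOH/H2O 4:1, 80 °C, 2 h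
Reagents that add atoms: none
Why: Béchamp-type reduction with iron reduces the nitro group chemoselectively, without the hydrodebromination or O-debenzylation that catalytic hydrogenation would cause.

**Step 7**
Reactants: 10 4-(benzyloxy)-3-(2,4-dibromophenoxy)-5-methoxyaniline
Product: 11 4-(benzyloxy)-2,6-dibromo-3-(2,4-dibromophenoxy)-5-methoxyaniline
Conditions: NBS (2.05 equiv), MeCN, −10 °C → rt, dark
Reagents that add atoms: N-bromosuccinimide, O=C1CCC(=O)N1Br
Why: Electrophilic aromatic bromination is steered by the amino group to its two ortho positions, which are the only free sites of ring A and are further activated by OMe and OAr, whereas ring B carries two deactivating bromines and the benzyl phenyl is unactivated.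

**Step 8**
Reactants: 11 4-(benzyloxy)-2,6-dibromo-3-(2,4-dibromophenoxy)-5-methoxyaniline
Product: 13 1-(benzyloxy)-3,4,5-tribromo-2-(2,4-dibromophenoxy)-6-methoxybenzene, via aryldiazonium bromide 12 (not isolated)
Conditions: t-BuONO (1.5 equiv), CuBr2 (1.2 equiv), MeCN, slow addition of 11, 0 → 60 °C
Reagents that add atoms: CuBr2, [Cu+2].[Br-].[Br-]; tert-butyl nitrite, CC(C)(C)ON=O (its nitrogen stays only in 12)
Why: Non-aqueous Sandmeyer bromination diazotises even this weakly basic, doubly ortho-substituted aniline in homogeneous solution, and monovalent copper formed in situ reduces 12 to the aryl radical, which takes bromine from CuBr2 at the carbon that carried nitrogen.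

**Step 9**
Reactants: 13 1-(benzyloxy)-3,4,5-tribromo-2-(2,4-dibromophenoxy)-6-methoxybenzene
Product: 14 3,4,5-tribromo-2-(2,4-dibromophenoxy)-6-methoxyphenol (target)
Conditions: BCl3 (2 equiv, 1 M in CH2Cl2), pentamethylbenzene (3 equiv), CH2Cl2, −78 °C, 30 min; then H2O
Reagents that add atoms: none
Why: Lewis-acid debenzylation cleaves the twisted, doubly flanked central benzyl ether within minutes at −78 °C, where the aryl methyl ether, the diaryl ether and the five C–Br bonds are inert, while pentamethylbenzene traps the benzyl cation (Friedel–Crafts) before it can alkylate the product.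

**Compound list**
1 | 2,4-dibromophenol | Oc1ccc(Br)cc1Br | starting material
2 | methyl glycidyl ether (racemic) | COCC1CO1 | starting material
3 | 1-(2,4-dibromophenoxy)-3-methoxypropan-2-ol (racemic) | COCC(O)COc1ccc(Br)cc1Br | intermediate
4 | 1-(2,4-dibromophenoxy)-3-methoxypropan-2-one | COCC(=O)COc1ccc(Br)cc1Br | intermediate
5 | mucobromic acid, (Z)-2,3-dibromo-4-oxobut-2-enoic acid | OC(=O)/C(Br)=C(/Br)C=O | starting material
6 | sodium nitromalonaldehyde monohydrate | [Na+].[O-]C=C(C=O)[N+](=O)[O-].O | intermediate
7 | 4-(2,4-dibromophenoxy)-3-hydroxy-6-methoxy-2-nitro-5-oxohexanal (open-chain aldol adduct, diastereomer mixture, drawn neutral) | COCC(=O)C(Oc1ccc(Br)cc1Br)C(O)C(C=O)[N+](=O)[O-] | intermediate (not isolated)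
8 | 2-(2,4-dibromophenoxy)-6-methoxy-4-nitrophenol | COc1cc(cc(Oc2ccc(Br)cc2Br)c1O)[N+](=O)[O-] | intermediate
9 | 2-(benzyloxy)-1-(2,4-dibromophenoxy)-3-methoxy-5-nitrobenzene | COc1cc(cc(Oc2ccc(Br)cc2Br)c1OCc3ccccc3)[N+](=O)[O-] | intermediate
10 | 4-(benzyloxy)-3-(2,4-dibromophenoxy)-5-methoxyaniline | COc1cc(N)cc(Oc2ccc(Br)cc2Br)c1OCc3ccccc3 | intermediate
11 | 4-(benzyloxy)-2,6-dibromo-3-(2,4-dibromophenoxy)-5-methoxyaniline | COc1c(Br)c(N)c(Br)c(Oc2ccc(Br)cc2Br)c1OCc3ccccc3 | intermediate
12 | 4-(benzyloxy)-2,6-dibromo-3-(2,4-dibromophenoxy)-5-methoxybenzenediazonium bromide | COc1c(Br)c([N+]#N)c(Br)c(Oc2ccc(Br)cc2Br)c1OCc3ccccc3.[Br-] | intermediate (not isolated)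
13 | 1-(benzyloxy)-3,4,5-tribromo-2-(2,4-dibromophenoxy)-6-methoxybenzene | COc1c(Br)c(Br)c(Br)c(Oc2ccc(Br)cc2Br)c1OCc3ccccc3 | intermediate
14 | 3,4,5-tribromo-2-(2,4-dibromophenoxy)-6-methoxyphenol | COc1c(O)c(Oc2ccc(Br)cc2Br)c(Br)c(Br)c1Br | target

**Total steps:** 9. **Longest linear sequence:** 8 (steps 1, 2, 4, 5, 6, 7, 8, 9). Step 3 is a one-step side branch.

**Three steps most likely to fail**

Step 4. An α-aryloxy-α'-alkoxy ketone is an unusual partner for this condensation. Self-aldol of 4, loss of 2,4-dibromophenoxide from its enolate, or decay of 6 in base could lower the yield.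
The fallback sets out from 1 and comes back at 9. Commercial 2-methoxy-4-nitrophenol is iodinated ortho to the hydroxyl (NIS, cat. TFA, MeCN) to give 2-iodo-6-methoxy-4-nitrophenol F1. This is benzylated (BnBr, K2CO3, DMF) to 2-(benzyloxy)-1-iodo-3-methoxy-5-nitrobenzene F2. Oxidation in the presence of 1,3,5-trimethoxybenzene (mCPBA, TsOH·H2O, MeCN) gives [2-(benzyloxy)-3-methoxy-5-nitrophenyl](2,4,6-trimethoxyphenyl)iodonium 4-toluenesulfonate F3. Metal-free O-arylation of 1 with this salt (K2CO3, toluene, 55 °C) transfers the electron-poor, ortho-substituted nitroaryl group selectively and leaves every C–Br bond alone, giving 9.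

Step 8. The hindered, electron-rich diazonium ion 12 may undergo hydrodediazoniation. Bromide may also attack the benzylic CH2 para to the diazonium group and give a quinone diazide.
The fallback sets out from 11 and comes back at 14, and it makes the main failure mode productive. Compound 11 is deliberately deaminated (t-BuONO, DMF, 65 °C) to 3-(benzyloxy)-1,5-dibromo-2-(2,4-dibromophenoxy)-4-methoxybenzene F4. This is debenzylated (BCl3, pentamethylbenzene, CH2Cl2, −78 °C) to 3,5-dibromo-2-(2,4-dibromophenoxy)-6-methoxyphenol F5. The last bromine then enters by electrophilic substitution (Br2 1.05 equiv, AcOH, rt) at the only free site of ring A, which is para to the free hydroxyl, giving 14.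

Step 7. The very electron-rich aniline 10 may be oxidised by NBS to quinone-imine-type tars, or the second bromination may stall.
The fallback sets out from 10 and comes back at 14. Compound 10 is deaminated (NaNO2, aq. HCl, then H3PO2, 0 °C → rt) to 2-(benzyloxy)-1-(2,4-dibromophenoxy)-3-methoxybenzene F6. This is debenzylated (BCl3, pentamethylbenzene, CH2Cl2, −78 °C) to 2-(2,4-dibromophenoxy)-6-methoxyphenol F7. Exhaustive bromination (Br2 3.3 equiv, AcOH, rt → 50 °C) follows. The hydroxyl directs to C5, while OMe and OAr direct to C4 and C6. The trioxygenated ring A outcompetes the dibrominated ring B, giving 14.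

**Further compounds**
F1 | step 4 | 2-iodo-6-methoxy-4-nitrophenol | COc1cc(cc(I)c1O)[N+](=O)[O-]
F2 | step 4 | 2-(benzyloxy)-1-iodo-3-methoxy-5-nitrobenzene | COc1cc(cc(I)c1OCc2ccccc2)[N+](=O)[O-]
F3 | step 4 | [2-(benzyloxy)-3-methoxy-5-nitrophenyl](2,4,6-trimethoxyphenyl)iodonium 4-toluenesulfonate | COc1cc(OC)c([I+]c2cc(cc(OC)c2OCc3ccccc3)[N+](=O)[O-])c(OC)c1.Cc1ccc(cc1)S(=O)(=O)[O-]
F4 | step 8 | 3-(benzyloxy)-1,5-dibromo-2-(2,4-dibromophenoxy)-4-methoxybenzene | COc1c(Br)cc(Br)c(Oc2ccc(Br)cc2Br)c1OCc3ccccc3
F5 | step 8 | 3,5-dibromo-2-(2,4-dibromophenoxy)-6-methoxyphenol | COc1c(Br)cc(Br)c(Oc2ccc(Br)cc2Br)c1O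
F6 | step 7 | 2-(benzyloxy)-1-(2,4-dibromophenoxy)-3-methoxybenzene | COc1cccc(Oc2ccc(Br)cc2Br)c1OCc3ccccc3
F7 | step 7 | 2-(2,4-dibromophenoxy)-6-methoxyphenol | COc1cccc(Oc2ccc(Br)cc2Br)c1O
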